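The benzophenone is cut inside ring B, at the bond between the acyl-bearing carbon C1 and the methyl-bearing carbon C6. Ring B carries oxygen on C2 and C4, methyl on C6 and the aroyl group on C1. This is the substitution pattern of a linear 1,3,5,7-tetraketone folded by aldol condensation. The key step releases such a chain from a 4-pyranone with aqueous alkali and lets it aromatise in the same flask, so ring B and its C1–C6 bond arise from an isomeric precursor. That precursor is 2,6-dimethyl-4-pyranone acylated on one methyl group by the complete, MOM-protected ring A (3-chloro-4,6-dimethoxy-2-methoxymethoxybenzoyl).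

Key step: step 6

Remark on the chemistry: the target has no stereocentre, and its aryl–carbonyl axes are not expected to be configurationally stable. It is therefore treated as one achiral compound that needs no enantioselective step. Carbinol 7 is made as a racemate, and its only stereocentre disappears in step 5.

Step 1
Reactants: 1 3,5-dimethoxyphenol
Product: 2 2-chloro-3,5-dimethoxyphenol
Conditions: SO2Cl2 (1.0 equiv, slow addition), 2,2,6,6-tetramethylpiperidine (5 mol %), toluene, rt
Reagents that add atoms: sulfuryl chloride, O=S(=O)(Cl)Cl
Why: Electrophilic aromatic chlorination under secondary-amine catalysis, in which the N-chloroamine formed in the flask is held by a hydrogen bond to the phenol OH and hands chlorine to one of the two equivalent ortho carbons rather than to C4, while slow addition of a single equivalent limits double chlorination and any 4-chloro isomer can be removed at this cheap stage.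

Step 2
Reactants: 2 2-chloro-3,5-dimethoxyphenol
Product: 3 3-chloro-2-hydroxy-4,6-dimethoxybenzaldehyde
Conditions: (CH2O)n (6 equiv), anhydrous MgCl2 (2 equiv), Et3N (4 equiv), MeCN, reflux; 1 M HCl work-up
Reagents that add atoms: paraformaldehyde (as formaldehyde), C=O
Why: Casnati–Skattebøl ortho-formylation: the magnesium phenoxide binds formaldehyde and transfers it only to an ortho carbon, the chlorine leaves C6 as the sole open ortho site, and a second formaldehyde takes up hydride to raise the benzylic alkoxide to the aldehyde.

Step 3
Reactants: 3 3-chloro-2-hydroxy-4,6-dimethoxybenzaldehyde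
Product: 4 3-chloro-4,6-dimethoxy-2-(methoxymethoxy)benzaldehyde
Conditions: NaH (1.2 equiv), DMF, 0 °C; MOMCl (1.3 equiv), 0 °C → rt
Reagents that add atoms: chloromethyl methyl ether (MOMCl), COCCl
Why: Williamson-type O-alkylation of the fully formed sodium phenoxide with the highly reactive MOMCl overcomes the hydrogen bond to the aldehyde, and the base-stable acetal removes the acidic proton before step 4 and stops O-2 of ring A from cyclising onto the polyketone in step 6.

Step 4
Reactants: 5 2,6-dimethyl-4H-pyran-4-one; 4 3-chloro-4,6-dimethoxy-2-(methoxymethoxy)benzaldehyde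
Product: 7 rac-2-{2-[3-chloro-4,6-dimethoxy-2-(methoxymethoxy)phenyl]-2-hydroxyethyl}-6-methyl-4H-pyran-4-one, via lithiated pyranone 6 (not isolated)
Conditions: 5 (1.3 equiv), LiHMDS (1.2 equiv), THF, −78 °C, 45 min; 4 in THF, −78 °C, 2 h; AcOH in THF, −78 °C
Reagents that add atoms: lithium hexamethyldisilazide, [Li]N([Si](C)(C)C)[Si](C)(C)C (supplies the lithium of 6 only; nothing of it stays in 7)
Why: Lateral lithiation of a 2-methyl-4-pyranone gives a vinylogous enolate that reacts at its exocyclic carbon in an aldol-type 1,2-addition to the non-enolisable aldehyde, the slight excess of 5 over base leaves no amide to attack the aldehyde, the cold acid quench forestalls retro-addition and loss of water, and the new carbinol centre is formed as a racemate that step 5 erases.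

Step 5
Reactants: 7 rac-2-{2-[3-chloro-4,6-dimethoxy-2-(methoxymethoxy)phenyl]-2-hydroxyethyl}-6-methyl-4H-pyran-4-one
Product: 8 2-{2-[3-chloro-4,6-dimethoxy-2-(methoxymethoxy)phenyl]-2-oxoethyl}-6-methyl-4H-pyran-4-one
Conditions: IBX (1.5 equiv), DMSO, rt
Reagents that add atoms: none
Why: IBX oxidation of a secondary benzylic alcohol proceeds without base or strong acid, is established for β-hydroxy carbonyl compounds that give enolisable 1,3-dicarbonyl-type products, and leaves MOM ether, aryl chloride and pyranone untouched.

Step 6
Reactants: 8 2-{2-[3-chloro-4,6-dimethoxy-2-(methoxymethoxy)phenyl]-2-oxoethyl}-6-methyl-4H-pyran-4-one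
Product: 10 [3-chloro-4,6-dimethoxy-2-(methoxymethoxy)phenyl](2,4-dihydroxy-6-methylphenyl)methanone, via open-chain tetraketone 9 (not isolated)
Conditions: 2 M aq. KOH (6 equiv), 1,4-dioxane, Ar, rt → 45 °C; AcOH to pH 5, 0 °C
Reagents that add atoms: potassium hydroxide/water, [K+].[OH-] (its oxygen enters 9 at C7 and leaves again as water on aromatisation, so 10 is an isomer of 8)
Why: Hydroxide first removes a proton from the aroyl-flanked CH2, then adds in conjugate fashion to the methyl-bearing pyranone carbon C6 (the terminus remote from the exocyclic enolate), and cleavage of the ring C–O bond unmasks the enolised 1-aryl-octane-1,3,5,7-tetraone 9. Carbon C2 of its C1–C3 β-diketonate adds to the C7 methyl ketone, water is lost by E1cB and tautomerisation to the resorcinolate makes the sequence irreversible, so bond C1–C6 of ring B and ring B itself arise in one operation. The closest known reaction type is the alkali-induced opening of 2,6-dimethyl-4-pyranone and its side-chain-acylated derivatives followed by intramolecular aldol condensation of the released polyketone to orcinol-type phenols. Ring B closes in the favoured 6-(enolendo)-exo-trig mode, and no stereocentre survives because the aldol carbinol is dehydrated. The step needs folding selectivity among three six-membered options (C2→C7, C6→C1, C8→C3): C1 is shut off as an electrophile by its two ortho substituents (OMe, OMOM) and by donation from the trioxygenated ring A, and C8 is a simple ketone α-position far less acidic than the doubly activated C2. The MOM ether keeps O-2 of ring A from closing a chromone on C3, and the moderate temperature keeps the new ring B 2-phenoxide from displacing an ortho alkoxy group of ring A (xanthone formation).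

Step 7
Reactants: 10 [3-chloro-4,6-dimethoxy-2-(methoxymethoxy)phenyl](2,4-dihydroxy-6-methylphenyl)methanone
Product: 11 [3-chloro-4,6-dimethoxy-2-(methoxymethoxy)phenyl][2-hydroxy-4-(methoxymethoxy)-6-methylphenyl]methanone
Conditions: MOMCl (1.05 equiv), K2CO3 (1.2 equiv), acetone, 0 °C → rt
Reagents that add atoms: chloromethyl methyl ether (MOMCl), COCCl
Why: Chemoselective Williamson etherification: the 4-OH para to the ketone is free and the more acidic one, whereas the 2-OH is locked in a six-membered hydrogen bond to the carbonyl and crowded by the aroyl group, so one equivalent of MOMCl with a weak base should take O-4 only, as is routine for 2,4-dihydroxyaryl ketones.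

Step 8
Reactants: 11 [3-chloro-4,6-dimethoxy-2-(methoxymethoxy)phenyl][2-hydroxy-4-(methoxymethoxy)-6-methylphenyl]methanone
Product: 12 [3-chloro-4,6-dimethoxy-2-(methoxymethoxy)phenyl][2-methoxy-4-(methoxymethoxy)-6-methylphenyl]methanone
Conditions: MeI (3 equiv), K2CO3 (2 equiv), DMF, rt → 40 °C
Reagents that add atoms: iodomethane, CI
Why: Williamson methylation of the only remaining acidic site, the chelated phenol, is driven by a polar aprotic solvent and excess MeI, and the low temperature avoids intramolecular displacement of an ortho alkoxy group by the phenoxide.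

Step 9
Reactants: 12 [3-chloro-4,6-dimethoxy-2-(methoxymethoxy)phenyl][2-methoxy-4-(methoxymethoxy)-6-methylphenyl]methanone
Product: 13 (3-chloro-2-hydroxy-4,6-dimethoxyphenyl)(4-hydroxy-2-methoxy-6-methylphenyl)methanone (target)
Conditions: HCl (1.25 M in MeOH), 40 °C
Reagents that add atoms: none
Why: Acid-catalysed acetal exchange with methanol removes both aryl MOM ethers in one operation, while the aryl methyl ethers, the aryl chloride and the diaryl ketone are inert to dilute methanolic acid.

Compound list
1 | 3,5-dimethoxyphenol | COc1cc(O)cc(OC)c1 | starting material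
2 | 2-chloro-3,5-dimethoxyphenol | COc1cc(O)c(Cl)c(OC)c1 | intermediate
3 | 3-chloro-2-hydroxy-4,6-dimethoxybenzaldehyde | COc1cc(OC)c(C=O)c(O)c1Cl | intermediate
4 | 3-chloro-4,6-dimethoxy-2-(methoxymethoxy)benzaldehyde | COCOc1c(Cl)c(OC)cc(OC)c1C=O | intermediate
5 | 2,6-dimethyl-4H-pyran-4-one | Cc1cc(=O)cc(C)o1 | starting material
6 | [(6-methyl-4-oxo-4H-pyran-2-yl)methyl]lithium (lithiated pyranone, not isolated) | [Li]Cc1cc(=O)cc(C)o1 | intermediate
7 | rac-2-{2-[3-chloro-4,6-dimethoxy-2-(methoxymethoxy)phenyl]-2-hydroxyethyl}-6-methyl-4H-pyran-4-one | Cc1cc(=O)cc(CC(O)c2c(OC)cc(OC)c(Cl)c2OCOC)o1 | intermediate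
8 | 2-{2-[3-chloro-4,6-dimethoxy-2-(methoxymethoxy)phenyl]-2-oxoethyl}-6-methyl-4H-pyran-4-one | Cc1cc(=O)cc(CC(=O)c2c(OC)cc(OC)c(Cl)c2OCOC)o1 | intermediate
9 | 1-[3-chloro-4,6-dimethoxy-2-(methoxymethoxy)phenyl]octane-1,3,5,7-tetraone (drawn as the all-keto form, not isolated) | CC(=O)CC(=O)CC(=O)CC(=O)c1c(OC)cc(OC)c(Cl)c1OCOC | intermediate
10 | [3-chloro-4,6-dimethoxy-2-(methoxymethoxy)phenyl](2,4-dihydroxy-6-methylphenyl)methanone | COCOc1c(Cl)c(OC)cc(OC)c1C(=O)c1c(C)cc(O)cc1O | intermediate
11 | [3-chloro-4,6-dimethoxy-2-(methoxymethoxy)phenyl][2-hydroxy-4-(methoxymethoxy)-6-methylphenyl]methanone | COCOc1cc(C)c(C(=O)c2c(OC)cc(OC)c(Cl)c2OCOC)c(O)c1 | intermediate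
12 | [3-chloro-4,6-dimethoxy-2-(methoxymethoxy)phenyl][2-methoxy-4-(methoxymethoxy)-6-methylphenyl]methanone | COCOc1cc(C)c(C(=O)c2c(OC)cc(OC)c(Cl)c2OCOC)c(OC)c1 | intermediate
13 | (3-chloro-2-hydroxy-4,6-dimethoxyphenyl)(4-hydroxy-2-methoxy-6-methylphenyl)methanone | COc1cc(OC)c(C(=O)c2c(C)cc(O)cc2OC)c(O)c1Cl | target

Total step count: 9. Longest linear sequence: 9 steps (1 → 13). Compound 5 is purchased and enters in step 4.

Steps most likely to fail

Step 6. The pyranone is deactivated by its own side-chain enolate and may open slowly. The released chain may fragment by retro-Claisen attack of hydroxide, fold in another mode, or re-close to a pyranone on acidification.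
- The fallback gives up the biomimetic closure and joins two finished rings by aryllithium addition. It sets out from 2 and comes back to the route at 12.
- Phenol 2 is protected (NaH, MOMCl, DMF) as 2-chloro-1,5-dimethoxy-3-(methoxymethoxy)benzene F1.
- Commercial 2,4-dihydroxy-6-methylbenzaldehyde (Cc1cc(O)cc(O)c1C=O) is etherified at its non-chelated 4-OH (MOMCl, K2CO3, acetone) to 2-hydroxy-4-(methoxymethoxy)-6-methylbenzaldehyde F2.
- F2 is then methylated (MeI, K2CO3, DMF) to 2-methoxy-4-(methoxymethoxy)-6-methylbenzaldehyde F3.
- Directed ortho-lithiation of F1 (n-BuLi, THF, 0 °C) should occur between OMOM and OMe, because the 3-methoxy group is buttressed by chlorine and turns its methyl towards C4. This gives [3-chloro-4,6-dimethoxy-2-(methoxymethoxy)phenyl]lithium F4.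
- F4 adds to F3 at −78 °C to give rac-[3-chloro-4,6-dimethoxy-2-(methoxymethoxy)phenyl][2-methoxy-4-(methoxymethoxy)-6-methylphenyl]methanol F5, and IBX oxidation of F5 delivers 12.

Step 4. The addition to the doubly ortho-substituted aldehyde may revert. The electron-rich benzylic alkoxide may also lose water to give a styrylpyranone, during the reaction or on the way to step 5.
- The fallback raises the electrophile to the acid oxidation level and uses a Claisen-type C-acylation. This removes the carbinol stage and makes step 5 unnecessary. It sets out from 4 and comes back at 8.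
- Aldehyde 4 is oxidised with Ag2O in aqueous NaOH/THF, chosen so that no chlorinating species meets the activated C5–H. The product is 3-chloro-4,6-dimethoxy-2-(methoxymethoxy)benzoic acid F6.
- Carbonyldiimidazole in THF converts F6 under neutral conditions into [3-chloro-4,6-dimethoxy-2-(methoxymethoxy)phenyl](1H-imidazol-1-yl)methanone F7.
- F7 is added at −78 °C to two equivalents of 6. The second equivalent takes up the acidic proton of the product, and a cold AcOH quench should release 8.

Step 1. The chlorinating agent may attack C4, between the two methoxy groups, or chlorinate twice. Either would cost material and require a difficult separation.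
- The fallback replaces electrophilic substitution by two directed ortho-metalations, so that coordination to the acetal fixes both positions. It sets out from 1 and comes back at 4 in the same number of steps.
- Phenol 1 is protected (NaH, MOMCl, DMF) as 1,3-dimethoxy-5-(methoxymethoxy)benzene F8.
- n-BuLi in THF at 0 °C should metalate between OMOM, the stronger director, and OMe to give [2,4-dimethoxy-6-(methoxymethoxy)phenyl]lithium F9.
- Hexachloroethane at −78 °C converts F9 into 2-chloro-1,5-dimethoxy-3-(methoxymethoxy)benzene F1, the same compound as in the fallback to step 6.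
- A second lithiation of F1 gives [3-chloro-4,6-dimethoxy-2-(methoxymethoxy)phenyl]lithium F4, and quenching with DMF gives 4.

Further compounds
F1 | step 6 | 2-chloro-1,5-dimethoxy-3-(methoxymethoxy)benzene | COCOc1cc(OC)cc(OC)c1Cl
F2 | step 6 | 2-hydroxy-4-(methoxymethoxy)-6-methylbenzaldehyde | COCOc1cc(C)c(C=O)c(O)c1
F3 | step 6 | 2-methoxy-4-(methoxymethoxy)-6-methylbenzaldehyde | COCOc1cc(C)c(C=O)c(OC)c1
F4 | step 6 | [3-chloro-4,6-dimethoxy-2-(methoxymethoxy)phenyl]lithium | [Li]c1c(OC)cc(OC)c(Cl)c1OCOC
F5 | step 6 | rac-[3-chloro-4,6-dimethoxy-2-(methoxymethoxy)phenyl][2-methoxy-4-(methoxymethoxy)-6-methylphenyl]methanol | COCOc1cc(C)c(C(O)c2c(OC)cc(OC)c(Cl)c2OCOC)c(OC)c1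
F6 | step 4 | 3-chloro-4,6-dimethoxy-2-(methoxymethoxy)benzoic acid | COCOc1c(Cl)c(OC)cc(OC)c1C(=O)O
F7 | step 4 | [3-chloro-4,6-dimethoxy-2-(methoxymethoxy)phenyl](1H-imidazol-1-yl)methanone | COCOc1c(Cl)c(OC)cc(OC)c1C(=O)n1ccnc1
F8 | step 1 | 1,3-dimethoxy-5-(methoxymethoxy)benzene | COCOc1cc(OC)cc(OC)c1
F9 | step 1 | [2,4-dimethoxy-6-(methoxymethoxy)phenyl]lithium | [Li]c1c(OC)cc(OC)cc1OCOC
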